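## Analysis of the target

The target (19, C18H10O8) is a bis-coumarin: a 7-hydroxycoumarin (unit A) whose C6 oxygen is bonded to C5' of a 6',7'-dihydroxycoumarin (unit B). It has no stereocentre, so the whole problem is the correct placement of oxygen and carbon substituents on two arenes. The carbocycle of unit A is an ordinary 1,2,4-trioxygenated benzene. The carbocycle of unit B is the hard part: five of its six positions are substituted (oxygen on C5', C6', C7' and C8a', carbon on C4a') and only C8' carries hydrogen. The bridging oxygen on C5' lies between C4a' and C6', both substituted, so a late arylation there would have to occur at a di-ortho-substituted, electron-rich carbon. The sensitive groups are the two lactones (opened by hydroxide or alkoxide, attacked by hydride and organometallic reagents) and the C6'/C7' catechol, which is prone to oxidation and should be uncovered last. The plan rests on the fact that the six benzene carbons of unit B divide into a two-carbon piece (C4a' and C5', the latter already bonded to the oxygen of unit A) and a four-carbon piece (C6', C7', C8', C8a') whose oxygen pattern is that of a squaric acid derivative.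

## Retrosynthetic reasoning

**19 from 18.** The three O–CH3 bonds are cut last. Methyl ethers withstand everything the route demands (heat, a ketene, a fluoride source, a boiling amine), and one Lewis-acid treatment removes all three while leaving the diaryl ether, which has no sp3 carbon on oxygen, intact. The catechol is therefore exposed only in the final step.

**18 from 16.** The pyranone of unit B is opened at the C3'=C4' bond and at the O1'–C2' bond, which leads to the salicylaldehyde 16 and a two-carbon stabilised ylide. Forward, olefination gives the cinnamate 17, which isomerises and lactonises in the same pot. Only this pyranone is built; that of unit A arrives ready-made in 3. This saves a ring construction, at the price that every step after step 2 must spare a lactone.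

**16 from 15 from 14.** These are adjustments at the carbon that becomes C4'. It is carried through the thermal step as a silyl-protected hydroxymethyl group, because in the key step this carbon sits on the alkyne and a formyl group there would reverse the polarisation of the triple bond. Desilylation to 15 and benzylic oxidation then give 16.

**14 from 5 and 9.** This is the central disconnection. The benzene ring of unit B is cut at C4a'–C8a' and C5'–C6', giving the aryl ynol ether 5 (C4a' and C5') and the cyclobutenone 9 (C6', C7', C8', C8a'). Cutting here means that the hindered C5'–O bond is never made on an arene, because the oxygen is already on the alkyne. The two methoxy groups of 9 become the C6' and C7' oxygens, the carbonyl of 9 becomes the C8a' phenol, and the CH2 of 9 becomes C8'–H. Forward, the cascade through 10, 11, 12 and 13 must join the silyloxymethyl-bearing alkyne carbon to the ketene carbonyl carbon, so that the aryloxy group ends up meta to the new phenol.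

**5 from 2 and 3; 2 from 1.** The O–C(sp) bond is cut to give the phenol 3 and the 1,1-dibromoalkene 2. Forward, a copper-catalysed C–O coupling gives the bromo enol ether 4, from which hydrogen bromide is eliminated. 2 is the dibromo-olefination product of the aldehyde 1. This route to an aryl ynol ether needs no organolithium reagent, which the lactone of 3 would not tolerate.

**9 from 8 from 7 from 6.** Dimethyl squarate 6 already holds the four ring carbons and both methoxy groups; one carbonyl has to become CH2. Hydride reduction gives the alcohol 7. The C4 oxygen is then removed reductively from the acetate 8, through a carbanion-like intermediate, and not by ionisation followed by hydride capture. The cation from 7 carries its charge on the methoxy-bearing terminus, so a nucleophilic hydride would enter there, move the double bond and spoil the oxygen pattern. The carbanion from 8 carries its charge on C4, away from the methoxy group, and protonation there gives 9.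

## Alternatives that were turned down

**Alternative 1:** Both pyranone rings are cut at O1–C8a and O1'–C8a', leading back to the diaryl ether bis-(E)-cinnamic acid A2. Forward, a flavin photocatalyst under blue light and air would isomerise both alkenes to the cis geometry and then oxidise each arene–carboxylate pair, so that each carboxylate closes on its ortho carbon. The product is the trimethyl ether A1, which is the same compound as 18.
- For it: A2 needs no oxygen on C8a or C8a'. It could be assembled from two simple benzaldehydes by one copper-mediated ether formation at a carbon activated by an ortho formyl group, followed by a double condensation. This reaches 19 in about four steps against ten, so on step economy it is clearly the stronger plan.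
- Against it: two separate C–H oxidations must succeed in one molecule. On ring A the carboxylate can close para or ortho to the bridging oxygen, and only the para mode gives A1. The second oxidation must occur in a molecule that already contains a coumarin, which absorbs light, quenches sensitisers and can photodimerise. The radical cations of so electron-rich a diaryl ether also have other outlets.
- Comparison: the chosen route is longer, but every lactone oxygen is placed by ground-state chemistry at a position fixed by the starting materials (O1 comes with 3, O1' is the carbonyl oxygen of 9). No regiochemical decision is left to an oxidation.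

**Alternative 2:** Here ring A, not ring B, is built. The C5–C6 and C8–C8a bonds are cut, giving the aryloxyacetone A3 (from the unit B phenol A6 by O-alkylation) and methyl acrylate A4. Under a strong alkoxide base the enolate of A3 would add to A4 through its aryloxy-bearing carbon (Michael reaction), and the methyl ketone would then close on the ester (Claisen condensation). The product is the 4-aryloxycyclohexane-1,3-dione A5, racemic, whose sp3 centre disappears on aromatisation. Dehydrogenation to the resorcinol A7, pyranone annulation and demethylation would follow.
- For it: the hindered C5' ether is made by a simple SN2 alkylation of a phenol, which on this point is as good as the chosen plan, and the reagents are cheap.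
- Against it: it presupposes A6, the pentasubstituted benzene of unit B with three contiguous oxygens in place and the C5' hydroxyl differentiated. That is the hard part of the target and would need a synthesis of its own. The strong base meets a lactone and a polymerisable acrylate, and the Michael step must use the aryloxymethylene and not the methyl carbon of A3. After the key step, a dehydrogenation next to an electron-rich coumarin and a regioselective acid-mediated annulation on A7 are still required.
- Comparison: the step count would be comparable or higher. The chosen route spends its ring-forming step on the difficult ring and buys the easy one.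

**Alternative 3:** Ring A is again the ring made. C5–C6 and C4a–C8a are cut to give the 1,3-dioxygenated ketene-acetal diene A8, which carries the unit B aryloxy group on its terminal carbon, and prop-2-ynal A9. A Diels–Alder reaction in which the nucleophilic terminus of A8 bonds to the β-carbon of A9, followed by loss of the acetal alkoxy group, would give the salicylaldehyde A10. Olefination and lactonisation as in step 9 would then lead to A1 (18).
- For it: the regiochemistry of such dienes with ynals is dependable. The aldehyde and phenol needed for the pyranone arrive in one step, so the endgame is two steps shorter than in the chosen route, and the C7 methoxy group is built in.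
- Against it: like alternative 2 it starts from A6 and leaves the pentasubstituted ring unsolved. A8 must be made by strong-base enolisation and silylation of an ester that contains a lactone. A substituent on the diene terminus slows the cycloaddition, and A9 polymerises readily. In the adduct the allylic aryloxy group at C6 is itself a leaving group and can be lost in competition with the wanted elimination.
- Comparison: the chosen route is stronger where the target is hardest and weaker only in the length of its endgame.

Key step: step 6

Assumption: 1, 3 and 6 are taken as purchasable, and the silyl group of A8 is taken to be trimethylsilyl.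

## Route

Step 1
Reactants: 1 2-[(tert-butyldimethylsilyl)oxy]acetaldehyde
Product: 2 tert-butyl[(3,3-dibromoprop-2-en-1-yl)oxy]dimethylsilane
Conditions: CBr4, PPh3, CH2Cl2, 0 °C
Reagents that add atoms: carbon tetrabromide, BrC(Br)(Br)Br
Why: Corey–Fuchs dibromo-olefination, a Wittig reaction of the ylide formed in the flask from PPh3 and CBr4 with an unhindered aldehyde; the short, cold reaction should leave the primary silyl ether intact.

Step 2
Reactants: 2 tert-butyl[(3,3-dibromoprop-2-en-1-yl)oxy]dimethylsilane; 3 isoscopoletin (6-hydroxy-7-methoxy-2H-chromen-2-one)
Product: 5 6-({3-[(tert-butyldimethylsilyl)oxy]prop-1-yn-1-yl}oxy)-7-methoxy-2H-chromen-2-one, via (Z)-1-bromo enol ether 4 (not isolated)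
Conditions: CuI (cat.), 2,2'-bipyridine (cat.), K3PO4, toluene, 110 °C; then KOtBu, 1,4-dioxane, rt
Reagents that add atoms: none
Why: Copper-catalysed (monovalent copper) Ullmann-type C–O coupling of a phenol with a 1,1-dibromoalkene, a known entry to aryl ynol ethers; the C–Br bond trans to the CH2OSi group is substituted, so 4 has H and Br anti and should lose HBr by E2 elimination with KOtBu at room temperature. The lactone tolerates K3PO4 in toluene, and the bulky alkoxide is used briefly and cold enough to limit attack at the lactone carbonyl.

Step 3
Reactants: 6 dimethyl squarate (3,4-dimethoxycyclobut-3-ene-1,2-dione)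
Product: 7 4-hydroxy-2,3-dimethoxycyclobut-2-en-1-one (racemic)
Conditions: LiAlH(OtBu)3, THF, −78 °C; aq. Rochelle salt
Reagents that add atoms: none
Why: 1,2-Addition of a bulky, mild aluminium hydride to one carbonyl of a squarate ester, known for dialkyl squarates; the remaining carbonyl is a vinylogous ester and is not reduced further at −78 °C. The new stereocentre is racemic and is removed in step 5.

Step 4
Reactants: 7 4-hydroxy-2,3-dimethoxycyclobut-2-en-1-one
Product: 8 2,3-dimethoxy-4-oxocyclobut-2-en-1-yl acetate (racemic)
Conditions: Ac2O, pyridine, DMAP (cat.), CH2Cl2, 0 °C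
Reagents that add atoms: acetic anhydride, CC(=O)OC(C)=O
Why: DMAP-catalysed O-acylation of a secondary alcohol under basic conditions, which avoid ionisation of the C4–O bond to the alkoxy-stabilised cyclobutenyl cation; the acetate is the leaving group for the reductive step.

Step 5
Reactants: 8 2,3-dimethoxy-4-oxocyclobut-2-en-1-yl acetate
Product: 9 2,3-dimethoxycyclobut-2-en-1-one
Conditions: SmI2, THF–MeOH, −78 °C
Reagents that add atoms: none
Why: Reductive cleavage of an α-acyloxy ketone by SmI2 (divalent samarium): ketyl formation, loss of acetate, a second electron transfer and protonation by MeOH. The carbanion is delocalised over C2 and C4, and protonation should occur at C4 because the methoxy group on C2 destabilises and shields that terminus, and because C4 protonation keeps the tetrasubstituted dialkoxy enone. The low temperature keeps 9 below the point at which it ring-opens.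

Step 6
Reactants: 5 6-({3-[(tert-butyldimethylsilyl)oxy]prop-1-yn-1-yl}oxy)-7-methoxy-2H-chromen-2-one; 9 2,3-dimethoxycyclobut-2-en-1-one
Product: 14 6-(2-{[(tert-butyldimethylsilyl)oxy]methyl}-3-hydroxy-5,6-dimethoxyphenoxy)-7-methoxy-2H-chromen-2-one, via vinylketene 10 (not isolated), via vinylcyclobutenone 11 (not isolated), via dienylketene 12 (not isolated), via cyclohexadienone 13 (not isolated)
Conditions: toluene, 110 °C, sealed tube; 9 in excess, added in portions
Reagents that add atoms: none
Why: Danheiser benzannulation, known for cyclobutenones with alkoxy- and silyloxyalkynes and applied here to an aryloxyalkyne and a 2,3-dialkoxycyclobutenone. Heating opens 9 by four-electron electrocyclic cleavage of its C1–C4 bond to the vinylketene 10, whose ketene C=C adds to the triple bond of 5 in a (2+2) cycloaddition to give 11. The selectivity needed is that the silyloxymethyl-bearing alkyne carbon bonds to the ketene carbonyl carbon; the oxygen lone pair of the ynol ether makes exactly that carbon nucleophilic, so C4a'–C8a' and C5'–C6' should form in this sense and the aryloxy carbon ends up meta to the future phenol. 11 then opens in a second four-electron electrocyclic reaction in which the methoxy group on the sp3 carbon rotates outward, as donor substituents do, which places the methoxyvinyl group cis to the ketene in 12. The benzene ring of unit B is closed by six-electron disrotatory electrocyclisation of 12, re-forming as C8'–C8a' the bond that was C4–C1 of 9, and the resulting dienone 13 tautomerises to the phenol 14. No stereocentre remains, since the one in 11 is racemic and is lost on ring opening. The lactone, the methyl ethers and the silyl ether are inert to heat in a neutral aprotic solvent, and an aryl ynol ether cannot fragment by the retro-ene path open to alkyl ynol ethers, so 5 should tolerate the temperature. 9 is used in excess and in portions because the ketene can also be consumed by self-reaction.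

Step 7
Reactants: 14 6-(2-{[(tert-butyldimethylsilyl)oxy]methyl}-3-hydroxy-5,6-dimethoxyphenoxy)-7-methoxy-2H-chromen-2-one
Product: 15 6-[3-hydroxy-2-(hydroxymethyl)-5,6-dimethoxyphenoxy]-7-methoxy-2H-chromen-2-one
Conditions: TBAF, AcOH, THF, 0 °C to rt
Reagents that add atoms: none
Why: Fluoride cleavage of a primary silyl ether; acetic acid buffers the medium so that the lactone does not meet a basic alkoxide or phenoxide. A silyl group that has moved to the neighbouring phenol oxygen during step 6 would be removed in the same operation.

Step 8
Reactants: 15 6-[3-hydroxy-2-(hydroxymethyl)-5,6-dimethoxyphenoxy]-7-methoxy-2H-chromen-2-one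
Product: 16 2-hydroxy-4,5-dimethoxy-6-[(7-methoxy-2-oxo-2H-chromen-6-yl)oxy]benzaldehyde
Conditions: activated MnO2, CH2Cl2, rt
Reagents that add atoms: none
Why: Selective oxidation of a benzylic alcohol by MnO2, established for 2-hydroxybenzyl alcohols; the aldehyde is held by a hydrogen bond to the ortho phenol and should not be oxidised further.

Step 9
Reactants: 16 2-hydroxy-4,5-dimethoxy-6-[(7-methoxy-2-oxo-2H-chromen-6-yl)oxy]benzaldehyde
Product: 18 6,7-dimethoxy-5-[(7-methoxy-2-oxo-2H-chromen-6-yl)oxy]-2H-chromen-2-one, via ethyl cinnamate 17 (not isolated)
Conditions: Ph3P=CHCO2Et, N,N-diethylaniline, reflux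
Reagents that add atoms: ethyl (triphenylphosphoranylidene)acetate, CCOC(=O)C=P(c1ccccc1)(c1ccccc1)c1ccccc1
Why: Wittig olefination of a salicylaldehyde with a stabilised ylide; in the boiling amine the cinnamate 17 isomerises about its double bond and the phenol closes on the ester with loss of ethanol, the standard coumarin synthesis from salicylaldehydes. No strong base or nucleophile is present, so the lactone of unit A is not at risk.

Step 10
Reactants: 18 6,7-dimethoxy-5-[(7-methoxy-2-oxo-2H-chromen-6-yl)oxy]-2H-chromen-2-one
Product: 19 6-[(6,7-dihydroxy-2-oxo-2H-chromen-5-yl)oxy]-7-hydroxy-2H-chromen-2-one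
Conditions: BBr3 (excess), CH2Cl2, −78 °C to rt; then H2O
Reagents that add atoms: none
Why: Lewis-acid cleavage of aryl methyl ethers (boron coordinates the oxygen, bromide attacks the methyl carbon), established for methoxycoumarins; the diaryl ether has no alkyl carbon to attack and the lactones survive aqueous work-up, so the three phenols should be released in one operation.

## Compound list

1 | 2-[(tert-butyldimethylsilyl)oxy]acetaldehyde | CC(C)(C)[Si](C)(C)OCC=O | starting material
2 | tert-butyl[(3,3-dibromoprop-2-en-1-yl)oxy]dimethylsilane | BrC(Br)=CCO[Si](C)(C)C(C)(C)C | intermediate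
3 | isoscopoletin (6-hydroxy-7-methoxy-2H-chromen-2-one) | COc1cc2oc(=O)ccc2cc1O | starting material
4 | 6-({(1Z)-1-bromo-3-[(tert-butyldimethylsilyl)oxy]prop-1-en-1-yl}oxy)-7-methoxy-2H-chromen-2-one | COc1cc2oc(=O)ccc2cc1O/C(Br)=C/CO[Si](C)(C)C(C)(C)C | intermediate (not isolated)
5 | 6-({3-[(tert-butyldimethylsilyl)oxy]prop-1-yn-1-yl}oxy)-7-methoxy-2H-chromen-2-one | COc1cc2oc(=O)ccc2cc1OC#CCO[Si](C)(C)C(C)(C)C | intermediate
6 | dimethyl squarate (3,4-dimethoxycyclobut-3-ene-1,2-dione) | COC1=C(OC)C(=O)C1=O | starting material
7 | 4-hydroxy-2,3-dimethoxycyclobut-2-en-1-one (racemic) | COC1=C(OC)C(=O)C1O | intermediate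
8 | 2,3-dimethoxy-4-oxocyclobut-2-en-1-yl acetate (racemic) | COC1=C(OC)C(=O)C1OC(C)=O | intermediate
9 | 2,3-dimethoxycyclobut-2-en-1-one | COC1=C(OC)C(=O)C1 | intermediate
10 | 2,3-dimethoxybuta-1,3-dien-1-one | C=C(OC)C(OC)=C=O | intermediate (not isolated)
11 | 2-{[(tert-butyldimethylsilyl)oxy]methyl}-4-methoxy-4-(1-methoxyethenyl)-3-[(7-methoxy-2-oxo-2H-chromen-6-yl)oxy]cyclobut-2-en-1-one (racemic) | COC(=C)C1(OC)C(=O)C(CO[Si](C)(C)C(C)(C)C)=C1Oc1cc2ccc(=O)oc2cc1OC | intermediate (not isolated)
12 | (3Z)-2-{[(tert-butyldimethylsilyl)oxy]methyl}-4,5-dimethoxy-3-[(7-methoxy-2-oxo-2H-chromen-6-yl)oxy]hexa-1,3,5-trien-1-one | O=C=C(CO[Si](C)(C)C(C)(C)C)/C(Oc1cc2ccc(=O)oc2cc1OC)=C(/OC)C(OC)=C | intermediate (not isolated)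
13 | 2-{[(tert-butyldimethylsilyl)oxy]methyl}-4,5-dimethoxy-3-[(7-methoxy-2-oxo-2H-chromen-6-yl)oxy]cyclohexa-2,4-dien-1-one | O=C1CC(OC)=C(OC)C(Oc2cc3ccc(=O)oc3cc2OC)=C1CO[Si](C)(C)C(C)(C)C | intermediate (not isolated)
14 | 6-(2-{[(tert-butyldimethylsilyl)oxy]methyl}-3-hydroxy-5,6-dimethoxyphenoxy)-7-methoxy-2H-chromen-2-one | COc1cc2oc(=O)ccc2cc1Oc1c(OC)c(OC)cc(O)c1CO[Si](C)(C)C(C)(C)C | intermediate
15 | 6-[3-hydroxy-2-(hydroxymethyl)-5,6-dimethoxyphenoxy]-7-methoxy-2H-chromen-2-one | COc1cc2oc(=O)ccc2cc1Oc1c(OC)c(OC)cc(O)c1CO | intermediate
16 | 2-hydroxy-4,5-dimethoxy-6-[(7-methoxy-2-oxo-2H-chromen-6-yl)oxy]benzaldehyde | COc1cc2oc(=O)ccc2cc1Oc1c(OC)c(OC)cc(O)c1C=O | intermediate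
17 | ethyl (2E)-3-{2-hydroxy-4,5-dimethoxy-6-[(7-methoxy-2-oxo-2H-chromen-6-yl)oxy]phenyl}prop-2-enoate | CCOC(=O)/C=C/c1c(O)cc(OC)c(OC)c1Oc1cc2ccc(=O)oc2cc1OC | intermediate (not isolated)
18 | 6,7-dimethoxy-5-[(7-methoxy-2-oxo-2H-chromen-6-yl)oxy]-2H-chromen-2-one | COc1cc2oc(=O)ccc2cc1Oc1c(OC)c(OC)cc2oc(=O)ccc12 | intermediate
19 | 6-[(6,7-dihydroxy-2-oxo-2H-chromen-5-yl)oxy]-7-hydroxy-2H-chromen-2-one | O=c1ccc2cc(Oc3c(O)c(O)cc4oc(=O)ccc34)c(O)cc2o1 | target

## Step count and least certain steps

Total: 10 steps. Longest linear sequence: 8 steps (steps 3, 4, 5, 6, 7, 8, 9 and 10, from 6); the other branch runs over 7 steps (1, 2, 6 to 10).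

**Step 6 (key step).** The most likely failure is slow capture of the ketene. An aryloxy group, and a coumarinyl one in particular, is a weaker donor than the alkoxy and silyloxy groups for which the reaction is established, and the dimethoxy ketene is itself electron-rich, so self-reaction of the ketene may outrun the (2+2) step. Two further risks are acylation of the newly formed phenol by ketene, and a ring opening of the vinylogous-ester cyclobutenone slow enough to demand temperatures at which the ynol ether degrades. Fallback, from 3 back to 16, forming the C5'–O bond by nucleophilic aromatic substitution on a preformed ring: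
- Purchasable 3-fluoro-4,5-dimethoxybenzaldehyde would be oxidised (H2O2, cat. H2SO4, MeOH; Baeyer–Villiger-type aryl migration with methanolysis of the aryl formate in the same pot) to 3-fluoro-4,5-dimethoxyphenol F1.
- F1 would be protected (MOMCl, iPr2NEt, CH2Cl2) as 1-fluoro-2,3-dimethoxy-5-(methoxymethoxy)benzene F2.
- F2 would be lithiated at the position between fluorine and the acetal oxygen (n-BuLi, THF, −78 °C) and formylated with DMF to 2-fluoro-3,4-dimethoxy-6-(methoxymethoxy)benzaldehyde F3.
- The phenoxide of 3 (K2CO3, DMF, about 110 °C) would displace the fluoride, which is activated by the ortho formyl group, to give 3,4-dimethoxy-6-(methoxymethoxy)-2-[(7-methoxy-2-oxo-2H-chromen-6-yl)oxy]benzaldehyde F4.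
- HCl in MeOH would remove the acetal and give 16, from which steps 9 and 10 follow unchanged.

**Step 5.** Protonation may occur at the methoxy-bearing terminus instead of C4, which would shift the double bond and lead to the wrong oxygen pattern. Electron transfer to a vinylogous-ester carbonyl may also be slow, and the strained enone may be over-reduced. Fallback, from 7 back to 9, by a radical chain in place of electron transfer (Barton–McCombie deoxygenation). 7 would be converted with 1,1'-thiocarbonyldiimidazole (DMAP cat., CH2Cl2, rt) into O-(2,3-dimethoxy-4-oxocyclobut-2-en-1-yl) 1H-imidazole-1-carbothioate F5. Reduction with Bu3SnH and Et3B with a trace of air in toluene at 0 °C should give 9. Hydrogen-atom transfer from the hydridic tin hydride is polarity-matched at the carbonyl-flanked, methoxy-free carbon C4.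

**Step 2.** The dibromoalkene may lose HBr before it couples, or a second phenol may substitute the remaining bromide. In the elimination stage, tert-butoxide may open the lactone of unit A. Fallback, from 4 (now isolated after the copper step) back to 5, by fluoride-induced elimination with a deprotection and reprotection detour. TBAF in DMF at rt should effect anti-elimination of HBr without attacking the lactone, and at the same time remove the silyl group, giving 6-[(3-hydroxyprop-1-yn-1-yl)oxy]-7-methoxy-2H-chromen-2-one F6. Re-silylation (TBSCl, imidazole, CH2Cl2) returns 5.

**Step 9.** The formyl group lies between two ortho substituents, so olefination may be slow at a temperature where the electron-rich diaryl ether begins to decompose, and isomerisation of the cinnamate may be incomplete. Fallback, from 16 back to 18, by Knoevenagel condensation in place of the Wittig reaction. 16 and Meldrum's acid (piperidinium acetate, EtOH, reflux) should condense and lactonise directly to 6,7-dimethoxy-5-[(7-methoxy-2-oxo-2H-chromen-6-yl)oxy]-2-oxo-2H-chromene-3-carboxylic acid F7. Here the cis relation of phenol and carbonyl is built in, so no double-bond isomerisation is needed. Decarboxylation (Cu powder, quinoline, about 200 °C) gives 18.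

## Further compounds

F1 | step 6 | 3-fluoro-4,5-dimethoxyphenol | Oc1cc(F)c(OC)c(OC)c1
F2 | step 6 | 1-fluoro-2,3-dimethoxy-5-(methoxymethoxy)benzene | COCOc1cc(F)c(OC)c(OC)c1
F3 | step 6 | 2-fluoro-3,4-dimethoxy-6-(methoxymethoxy)benzaldehyde | COCOc1cc(OC)c(OC)c(F)c1C=O
F4 | step 6 | 3,4-dimethoxy-6-(methoxymethoxy)-2-[(7-methoxy-2-oxo-2H-chromen-6-yl)oxy]benzaldehyde | COCOc1cc(OC)c(OC)c(Oc2cc3ccc(=O)oc3cc2OC)c1C=O
F5 | step 5 | O-(2,3-dimethoxy-4-oxocyclobut-2-en-1-yl) 1H-imidazole-1-carbothioate (racemic) | COC1=C(OC)C(=O)C1OC(=S)n1ccnc1
F6 | step 2 | 6-[(3-hydroxyprop-1-yn-1-yl)oxy]-7-methoxy-2H-chromen-2-one | COc1cc2oc(=O)ccc2cc1OC#CCO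
F7 | step 9 | 6,7-dimethoxy-5-[(7-methoxy-2-oxo-2H-chromen-6-yl)oxy]-2-oxo-2H-chromene-3-carboxylic acid | COc1cc2oc(=O)ccc2cc1Oc1c(OC)c(OC)cc2oc(=O)c(C(=O)O)cc12
A1 | alternative 1 | 6,7-dimethoxy-5-[(7-methoxy-2-oxo-2H-chromen-6-yl)oxy]-2H-chromen-2-one (identical with 18) | COc1cc2oc(=O)ccc2cc1Oc1c(OC)c(OC)cc2oc(=O)ccc12
A2 | alternative 1 | (2E)-3-(2-{5-[(E)-2-carboxyethenyl]-2-methoxyphenoxy}-3,4-dimethoxyphenyl)prop-2-enoic acid | COc1ccc(/C=C/C(=O)O)cc1Oc1c(/C=C/C(=O)O)ccc(OC)c1OC
A3 | alternative 2 | 6,7-dimethoxy-5-(2-oxopropoxy)-2H-chromen-2-one | CC(=O)COc1c(OC)c(OC)cc2oc(=O)ccc12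
A4 | alternative 2 | methyl acrylate | C=CC(=O)OC
A5 | alternative 2 | 4-[(6,7-dimethoxy-2-oxo-2H-chromen-5-yl)oxy]cyclohexane-1,3-dione (racemic) | O=C1CC(=O)C(Oc2c(OC)c(OC)cc3oc(=O)ccc23)CC1
A6 | alternative 2 | 5-hydroxy-6,7-dimethoxy-2H-chromen-2-one | COc1cc2oc(=O)ccc2c(O)c1OC
A7 | alternative 2 | 5-(2,4-dihydroxyphenoxy)-6,7-dimethoxy-2H-chromen-2-one | Oc1ccc(Oc2c(OC)c(OC)cc3oc(=O)ccc23)c(O)c1
A8 | alternative 3 | 5-{[2,4-dimethoxy-4-(trimethylsilyloxy)buta-1,3-dien-1-yl]oxy}-6,7-dimethoxy-2H-chromen-2-one (double-bond geometry left open) | COC(O[Si](C)(C)C)=CC(OC)=COc1c(OC)c(OC)cc2oc(=O)ccc12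
A9 | alternative 3 | prop-2-ynal | C#CC=O
A10 | alternative 3 | 5-[(6,7-dimethoxy-2-oxo-2H-chromen-5-yl)oxy]-2-hydroxy-4-methoxybenzaldehyde | O=Cc1cc(Oc2c(OC)c(OC)cc3oc(=O)ccc23)c(OC)cc1O
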